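**Retrosynthetic overview**
- The target comes from its 5′,6′-acetonide by ketal hydrolysis (last step).
- The acetonide comes from one three-component radical step: a dioxolanyl radical (by decarboxylation) adds to isoprene to form C4′–C5′ and set C5′ trans to C6′, and 7-hydroxy-8-methoxycoumarin closes C1′–O on the resulting π-allyl.
- The radical precursor acid comes from D-erythronolactone (acetonide, MeLi, methylenation, oxidation). Lactone C3 becomes C6′; the lactone CH2O carbon leaves as CO2.
- The coumarin comes from 2-methoxyresorcinol and ethyl propiolate; 2-methoxyresorcinol comes from resorcinol (2-iodination, Cu methoxylation).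
- Rings: the benzene ring is bought; the pyranone ring is closed in step 3; the temporary dioxolane is made in step 4 and removed in step 9.

Assumption: side-chain atoms are numbered C1′ (OCH2) to C8′ (=CH2); the target is the threo (5′S,6′S) diol with (E) geometry at C2′=C3′.

**Route**

Step 1
Reactants: 1 resorcinol
Product: 2 2-iodobenzene-1,3-diol
Conditions: I2 (1.05 equiv), NaHCO3 (1.1 equiv), H2O, 0 °C to rt
Reagents that add atoms: iodine, II
Why: Electrophilic aromatic iodination; in aqueous bicarbonate the doubly ortho-activated C2 of the resorcinolate is iodinated selectively, a standard preparation of 2-iodoresorcinol.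

Step 2
Reactants: 2 2-iodobenzene-1,3-diol
Product: 3 2-methoxybenzene-1,3-diol
Conditions: NaOMe (5 equiv), CuI (10 mol %), MeOH/DMF 1:1, 110 °C (sealed); then aq. HCl
Reagents that add atoms: sodium methoxide, C[O-].[Na+]
Why: Ullmann-type Cu-catalysed methoxylation of an aryl iodide carrying free ortho-phenoxides, the same reaction type as the 5-halovanillin to syringaldehyde conversion.

Step 3
Reactants: 3 2-methoxybenzene-1,3-diol; 4 ethyl propiolate
Product: 5 7-hydroxy-8-methoxy-2H-chromen-2-one
Conditions: ZnCl2 (1.0 equiv), dioxane, 100 °C; then 1 M HCl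
Reagents that add atoms: none
Why: Pechmann-type coumarin synthesis with a propiolate (Lewis-acid hydroarylation ortho to one OH and para to the other, then lactonisation); the symmetric diol allows only one ring-closure product, with OH at C7 and OMe at C8.

Step 4
Reactants: 6 D-erythronolactone
Product: 7 (3aR,6aR)-2,2-dimethyldihydrofuro[3,4-d][1,3]dioxol-4(3aH)-one
Conditions: 2,2-dimethoxypropane, p-TsOH (cat.), acetone, rt
Reagents that add atoms: 2,2-dimethoxypropane, COC(C)(C)OC
Why: Acid-catalysed transketalisation of the cis-diol (acetonide protection); no stereocentre is touched.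

Step 5
Reactants: 7 (3aR,6aR)-2,2-dimethyldihydrofuro[3,4-d][1,3]dioxol-4(3aH)-one
Product: 8 (3aR,6aR)-2,2,4-trimethyltetrahydrofuro[3,4-d][1,3]dioxol-4-ol (hemiketal; both C4 epimers)
Conditions: MeLi (1.05 equiv), THF, −78 °C; AcOH quench at −78 °C
Reagents that add atoms: methyllithium, [Li]C
Why: Mono-addition of an organolithium to a γ-lactone; the lithium hemiketalate is stable at −78 °C, so only one methyl group adds and the two ring stereocentres are untouched.

Step 6
Reactants: 8 (3aR,6aR)-2,2,4-trimethyltetrahydrofuro[3,4-d][1,3]dioxol-4-ol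
Product: 9 [(4R,5S)-2,2-dimethyl-5-(prop-1-en-2-yl)-1,3-dioxolan-4-yl]methanol (cis)
Conditions: Ph3PCH3Br (3.0 equiv), KOtBu (2.9 equiv), THF, 0 to 50 °C
Reagents that add atoms: methyltriphenylphosphonium bromide, C[P+](c1ccccc1)(c1ccccc1)c1ccccc1.[Br-]
Why: Wittig methylenation of the ring-opened hydroxy-ketone tautomer of the hemiketal; no bond to either stereocentre is broken, and a slight deficit of base relative to the salt limits epimerisation at the ketone α-carbon (the future C6′).

Step 7
Reactants: 9 [(4R,5S)-2,2-dimethyl-5-(prop-1-en-2-yl)-1,3-dioxolan-4-yl]methanol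
Product: 11 (4S,5S)-2,2-dimethyl-5-(prop-1-en-2-yl)-1,3-dioxolane-4-carboxylic acid, via dioxolane-4-carbaldehyde 10 (not isolated)
Conditions: TEMPO (20 mol %), PhI(OAc)2 (2.2 equiv), MeCN/H2O 1:1, rt; extraction at pH 4
Reagents that add atoms: water, O
Why: TEMPO/PhI(OAc)2 oxidation of a primary alcohol through the aldehyde hydrate to the acid, tolerant of the 1,1-disubstituted alkene and the acetonide; epimerisation at C4 would not matter because this centre becomes the radical carbon.

Step 8
Reactants: 11 (4S,5S)-2,2-dimethyl-5-(prop-1-en-2-yl)-1,3-dioxolane-4-carboxylic acid; 12 isoprene; 5 7-hydroxy-8-methoxy-2H-chromen-2-one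
Product: 14 7-{[(2E)-4-[(4S,5S)-2,2-dimethyl-5-(prop-1-en-2-yl)-1,3-dioxolan-4-yl]-3-methylbut-2-en-1-yl]oxy}-8-methoxy-2H-chromen-2-one, via N-acyloxyphthalimide 13 (not isolated)
Conditions: N-hydroxyphthalimide (1.05 equiv), DIC (1.05 equiv), THF, rt, 2 h; then 5 (1.5 equiv), 12 (10 equiv), Pd(PPh3)4 (5 mol %), K2CO3 (20 mol %), DMA, degassed, 450 nm LEDs, rt
Reagents that add atoms: none
Why: Proposed new method: blue-light-excited Pd(0) reduces the in-situ N-acyloxyphthalimide 13 by single-electron transfer, loss of CO2 gives the secondary 2,2-dimethyl-1,3-dioxolan-4-yl radical, this adds to C1 of s-trans isoprene on the face anti to the neighbouring isopropenyl group (forming C4′–C5′ and setting C5′ as S in the trans-dioxolane, with E geometry inherited from the s-trans diene), the allyl radical recombines with Pd(I) to a π-allyl-Pd(II) species, and the phenoxide of 5 (regenerated by the released phthalimide anion) attacks its unsubstituted terminus to give the linear allyl aryl ether; the closest known reaction type is the visible-light Pd-catalysed three-component 1,4-carbofunctionalisation of 1,3-dienes with redox-active esters and N- or O-nucleophiles (interrupted radical Heck/Tsuji–Trost), combined with the known trans-selective C–C bond formation of tartrate-type dioxolanyl radicals.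

Step 9
Reactants: 14 7-{[(2E)-4-[(4S,5S)-2,2-dimethyl-5-(prop-1-en-2-yl)-1,3-dioxolan-4-yl]-3-methylbut-2-en-1-yl]oxy}-8-methoxy-2H-chromen-2-one
Product: 15 7-{[(2E,5S,6S)-5,6-dihydroxy-3,7-dimethylocta-2,7-dien-1-yl]oxy}-8-methoxy-2H-chromen-2-one
Conditions: AcOH/H2O 4:1, 40 °C
Reagents that add atoms: none
Why: Mild acid hydrolysis of the isopropylidene ketal at the ketal carbon only, so both carbinol C–O bonds and the (5′S,6′S) configuration are retained, while the allyl aryl ether and the lactone survive this acidity.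

**Compound list**
1 | resorcinol (benzene-1,3-diol) | Oc1cccc(O)c1 | starting material
2 | 2-iodobenzene-1,3-diol | Oc1cccc(O)c1I | intermediate
3 | 2-methoxybenzene-1,3-diol | COc1c(O)cccc1O | intermediate
4 | ethyl propiolate | C#CC(=O)OCC | starting material
5 | 7-hydroxy-8-methoxy-2H-chromen-2-one | COc1c(O)ccc2ccc(=O)oc12 | intermediate
6 | D-erythronolactone, (3R,4R)-3,4-dihydroxyoxolan-2-one | C1[C@H]([C@H](C(=O)O1)O)O | starting material
7 | (3aR,6aR)-2,2-dimethyldihydrofuro[3,4-d][1,3]dioxol-4(3aH)-one | C1[C@@H]2[C@H](C(=O)O1)OC(C)(C)O2 | intermediate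
8 | (3aR,6aR)-2,2,4-trimethyltetrahydrofuro[3,4-d][1,3]dioxol-4-ol (C4 epimers) | C1[C@@H]2[C@H](C(C)(O)O1)OC(C)(C)O2 | intermediate
9 | [(4R,5S)-2,2-dimethyl-5-(prop-1-en-2-yl)-1,3-dioxolan-4-yl]methanol (cis) | OC[C@@H]1[C@H](C(C)=C)OC(C)(C)O1 | intermediate
10 | (4S,5S)-2,2-dimethyl-5-(prop-1-en-2-yl)-1,3-dioxolane-4-carbaldehyde (cis) | O=C[C@@H]1[C@H](C(C)=C)OC(C)(C)O1 | intermediate
11 | (4S,5S)-2,2-dimethyl-5-(prop-1-en-2-yl)-1,3-dioxolane-4-carboxylic acid (cis) | OC(=O)[C@@H]1[C@H](C(C)=C)OC(C)(C)O1 | intermediate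
12 | isoprene (2-methylbuta-1,3-diene) | C=CC(C)=C | starting material
13 | 1,3-dioxoisoindolin-2-yl (4S,5S)-2,2-dimethyl-5-(prop-1-en-2-yl)-1,3-dioxolane-4-carboxylate | O=C(ON1C(=O)c2ccccc2C1=O)[C@@H]1[C@H](C(C)=C)OC(C)(C)O1 | intermediate
14 | 7-{[(2E)-4-[(4S,5S)-2,2-dimethyl-5-(prop-1-en-2-yl)-1,3-dioxolan-4-yl]-3-methylbut-2-en-1-yl]oxy}-8-methoxy-2H-chromen-2-one (trans-dioxolane) | C=C(C)[C@@H]1OC(C)(C)O[C@H]1C/C(C)=C/COc1ccc2ccc(=O)oc2c1OC | intermediate
15 | 7-{[(2E,5S,6S)-5,6-dihydroxy-3,7-dimethylocta-2,7-dien-1-yl]oxy}-8-methoxy-2H-chromen-2-one | C=C(C)[C@H](O)[C@@H](O)C/C(C)=C/COc1ccc2ccc(=O)oc2c1OC | target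

**Totals**
Total step count: 9. Longest linear sequence: 6 steps (steps 4 to 9, from 6 to 15).

**Three steps most likely to fail**

Step 8 (three-component radical 1,4-oxyalkylation). Risks are N-allylation by the phthalimide anion instead of the phenoxide, acyl transfer from 13 to the phenoxide, Pd-catalysed telomerisation of isoprene with 5, and mixtures of regio-, E/Z- and cis/trans-isomers. The fallback sets out from 11 and comes back at 14. The N-acyloxyphthalimide 13 is isolated (NHPI, DIC) and used in a two-component reductive photoredox radical allylation (Ru(bpy)3Cl2, Hantzsch ester, i-Pr2NEt, blue LEDs) with commercial 2-(prop-1-en-2-yl)oxirane. The same dioxolanyl radical adds trans to the alkene CH2 and the epoxide opens, giving (E)-4-[(4S,5S)-2,2-dimethyl-5-(prop-1-en-2-yl)-1,3-dioxolan-4-yl]-3-methylbut-2-en-1-ol F1 after chromatographic removal of the Z isomer. Mitsunobu etherification of this alcohol with 5 (PPh3, DIAD, THF) then gives 14.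

Step 2 (Cu methoxylation of the di-ortho-hydroxy aryl iodide). Risks are protodeiodination back to resorcinol and sluggish coupling of the dianion. The fallback sets out from 1 and comes back at 3. Resorcinol is protected as 1,3-bis(methoxymethoxy)benzene F2 (MOMCl, i-Pr2NEt), lithiated between the two ethers (n-BuLi, THF, 0 °C), borylated and oxidised (B(OMe)3; then H2O2, NaOH) to 2,6-bis(methoxymethoxy)phenol F3, methylated (MeI, K2CO3, acetone) to 2-methoxy-1,3-bis(methoxymethoxy)benzene F4, and the MOM groups are cleaved (HCl, MeOH) to give 3.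

Step 6 (Wittig on the hemiketal). Risks are low conversion of the closed hemiketal and base epimerisation at the ketone α-carbon, which would erode the C6′ configuration. The fallback sets out from 8 and comes back at 9. The weakly basic organocerium reagent from Me3SiCH2Li and CeCl3 (THF, −78 °C) adds to the open keto form to give the β-hydroxysilane 2-[(4R,5R)-5-(hydroxymethyl)-2,2-dimethyl-1,3-dioxolan-4-yl]-1-(trimethylsilyl)propan-2-ol F5, and Peterson elimination (KH, THF, 0 °C) gives 9.

**Further compounds**
F1 | step 8 | (E)-4-[(4S,5S)-2,2-dimethyl-5-(prop-1-en-2-yl)-1,3-dioxolan-4-yl]-3-methylbut-2-en-1-ol | C=C(C)[C@@H]1OC(C)(C)O[C@H]1C/C(C)=C/CO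
F2 | step 2 | 1,3-bis(methoxymethoxy)benzene | COCOc1cccc(OCOC)c1
F3 | step 2 | 2,6-bis(methoxymethoxy)phenol | COCOc1cccc(OCOC)c1O
F4 | step 2 | 2-methoxy-1,3-bis(methoxymethoxy)benzene | COCOc1cccc(OCOC)c1OC
F5 | step 6 | 2-[(4R,5R)-5-(hydroxymethyl)-2,2-dimethyl-1,3-dioxolan-4-yl]-1-(trimethylsilyl)propan-2-ol | OC[C@@H]1[C@H](C(C)(O)C[Si](C)(C)C)OC(C)(C)O1
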